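At early times the spring run climbs steeply: 33% of the starting material is already target at 0.250 min, a mean slope of 1.32 min⁻¹ of the charge.

| flask | starting material | enzyme | remark | time |
|---|---|---|---|---|
| spring | 0.050 M | 48 µM | run made earlier |  |
| winter | 0.050 M | 24 µM | run made earlier |  |
| autumn | 0.050 M | 96 µM | run made earlier |  |
| delta | 0.050 M | 48 µM | a tube with plug flow, the mixed feed as stated, residence time 5.0 min | 5.0 min |
| eta | 0.050 M (fed, over 4.00 min) | 48 µM | all but starting material at the start; starting material goes in evenly over 4.00 min, the run ends at 5.0 min | 5.0 min |
| alpha | 0.050 M | 48 µM | everything together in a closed stirred flask, run for 5.0 min | 5.0 min |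
| zeta | 0.050 M | 48 µM | one stirred flow tank at steady state, fed with the mixture as stated, mean residence time 5.0 min |  |

| run | time / min | target / % |
|---|---|---|
| spring | 0.250 | 33 |
| spring | 0.500 | 36 |
| spring | 1.33 | 43 |
| spring | 3.00 | 41 |
| winter | 0.250 | 15 |
| winter | 0.500 | 21 |
| winter | 1.33 | 23 |
| winter | 3.00 | 24 |
| autumn | 0.417 | 59 |
| autumn | 1.00 | 57 |
| autumn | 2.00 | 60 |
| autumn | 3.00 | 62 |

(standard deviation of a reading: 2 percentage points)

- the stated concentrations are those of everything mixed, before any reaction; amounts are the same in each set-up
- the analysis behind the earlier runs scatters by 2 percentage points, standard deviation
- the feed brings no volume worth counting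
- the earlier runs were made in a closed, stirred flask

* the set-up with the highest amount of target at the outlet or at the end, in percent of the starting material put in ("none" if the first two lie within 2 percentage points) (delta / eta / alpha / zeta / none)
* amount of target at the outlet or at the end, in percent of the starting material put in, delta
* amount of target at the outlet or at the end, in percent of the starting material put in, eta
* amount of target at the outlet or at the end, in percent of the starting material put in, alpha
* amount of target at the outlet or at the end, in percent of the starting material put in, zeta

Then the spring curve bends. Its last two readings average 42.0%, and the starting line reaches that level at 0.318 min, so the knee comes earlier than the third reading. The winter and autumn runs end at 24% and 62%. Reading the approach to the spring level as an exponential, the first two readings give clocks of 6.16 min⁻¹ and 3.89 min⁻¹, and I take their mean, r = 5.03 min⁻¹.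

Now eta. I replace the feed by its mean, 0.0125 M min⁻¹, and let r remove what comes in. The balance gives S, the standing level of starting material during the feed (a quasi-steady state), S = feed/r = 0.00249 M. That is 4.97% of the charge. So by this estimate eta's feed runs far below the concentration at which the closed runs began, and I do not take eta's yield from alpha's.

The forecast gives delta 42%, eta 42%, alpha 42%, zeta 40%, best: none. Its ground is “selectivity ignores concentration”.

The flask gives delta 42.0%, eta 52.4%, alpha 42.0%, zeta 39.9%, best: eta.

    starting material + enzyme → target + enzyme, rate k1*[starting material]*[enzyme]/(1 + ([starting material]/Km1)) (27.2 mM, k = 2520 M⁻¹ s⁻¹)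
    starting material + enzyme → spent catalyst (k = 0.189 M⁻¹ s⁻¹)
    starting material + target → side product (k = 2.32 M⁻¹ s⁻¹)

The main reason target goes missing in eta is the step in which starting material meets target: without it eta ends at >99.9%, not 52.4%. Slow dosing is a part of what eta gains: the same charge given at once ends at 42.0%. My S of 0.00249 M overshoots eta's highest level, 0.00168 M, but both lie under the scheme's crowding constant, 27.2 mM. The crowding factor, one plus the level over that constant, slows the making of target and not the step that eats it; it is 1.09 by S and at most 1.06 in eta, against 2.84 at the start of alpha.

In the neighbouring eta with 0.013 M of starting material, a quarter of the charge, the same balance gives S = 6.47 × 10⁻⁴ M and a crowding factor of 1.02. That flask ends at 80.6% target and 19.4% side product.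

(The numbers in the tables stem from a simulated flask from invented constants, noise included.)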